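Late in the delta run the sum of target and isomer holds still: it reads 112% at 25.0 min and 112% at 50.0 min. What target loses, the isomer gains, and the share asked for follows that exchange.

| flask | substrate | target | temperature | remark | time |
|---|---|---|---|---|---|
| epsilon | 20 mM (fed, over 1.0 min) | 2.8 mM | 35 °C | run made earlier; the fed solution adds 1.0 times the starting volume |  |
| delta | 20 mM (fed, over 1.0 min) | 4.4 mM | 60 °C | run made earlier; the fed solution adds 1.0 times the starting volume |  |
| gamma | 40 mM (fed, over 1.0 min) | 2 mM | 35 °C | run made earlier; the fed solution adds 1.0 times the starting volume |  |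
| violet | 20 mM (fed, over 1.0 min) | 2.00 mM | 60 °C | the fed solution adds 1.0 times the starting volume | 1.0 h |
| teal | 20 mM (fed, over 1.0 min) | 2.00 mM | 40 °C | the fed solution adds 1.0 times the starting volume | 1.0 h |
| grey | 20 mM (fed, over 1.0 min) | 2.00 mM | 80 °C | the fed solution adds 1.0 times the starting volume | 1.0 h |

- epsilon (time / h: target / %, isomer of the product / %): 0.500: 61.8, 1.9; 0.833: 81.3, 4.4; 1.33: 84.9, 9.2; 1.50: 84.4, 10.4; 2.50: 77.0, 18.8; 3.00: 72.9, 23.0
- delta (time / min: target / %, isomer of the product / %): 3.00: 57.3, 4.2; 10.0: 84.0, 25.4; 15.0: 71.9, 39.1; 25.0: 50.2, 62.3; 40.0: 29.1, 82.7; 50.0: 20.5, 91.3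
- gamma (time / h: target / %, isomer of the product / %): 0.250: 29.5, 0; 0.667: 69.9, 3.3; 1.00: 72.1, 5.7; 1.50: 68.8, 8.8; 3.00: 58.7, 18.9

(scatter of a reading: 0.3 percentage points)

- charges are per starting volume, the dose included; the dosed solution carries all of it

- which flask leads in share of target in all that became target or isomer of the product ("all alike" within 1.5 percentage points) (violet / teal / grey / all alike)
- share of target in all that became target or isomer of the product, violet
- share of target in all that became target or isomer of the product, teal
- share of target in all that became target or isomer of the product, grey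

This is my own reckoning, built one process at a time.

1. Growth of target from substrate, with nothing else. No isomer forms, so the share stands at 100%.

2. Add isomerisation, taken as first order in target. Between 1.50 h and 3.00 h, epsilon's isomer gains at 0.107 h⁻¹ per unit of target. Delta's target tail falls at 2.15 h⁻¹. Interpolating the logarithm linearly in temperature gives 0.195 h⁻¹ for teal. Now define the half-share time, ln(2) over this constant: the age of the target at which target and isomer stand equal, the zero of the scale. It is 3.56 h for teal and 0.322 h for violet. Counting the whole 1.0 h as age, the share is 82.3% in teal and 11.6% in violet.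

3. Add the lag phase of target growth. Epsilon reads 61.8% target at 0.500 h and delta reads 57.3% at 3.00 min, and I take these times as the mean moment at which target forms. The seeds differ (2.8 mM in epsilon, 4.4 mM in delta, 2.00 mM in the new flasks), so this is rough. Violet keeps delta's lag, and interpolation gives teal 0.315 h. With age equal to time minus lag, the share is 87.5% in teal and 13.0% in violet.

4. The rest. Delta's sum stays below the 122% of charge plus seed, and I treat that shortfall as a loss of substrate outside the share. Delta's target is still falling at 50.0 min, so I add no floor. Extrapolated, grey's half-share time is 1.75 min, which leaves hardly any target in the share. In this reckoning teal leads.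

The forecast names teal, with violet 15% (11% to 19%), teal 88% (85% to 91%) and grey 0.2% (0% to 3%): “Grey: essentially all isomerised.” Its violet stands above mine and its teal close to mine.

The simulation gives teal as the leader, with violet 13.7%, teal 87.2% and grey 5.26%, which is 5.1 percentage points above the forecast. Grey's target stands at 5.20% after 0.500 h and 5.18% after 10.0 h, thermodynamic control, and its equilibrium constant 18.0 gives a share of 5.26%. Teal's half-share time, used at 10.0 h, gives 15.2%, and the simulation gives 14.7%.

    substrate + target → 2 target (k = 3.34 L mol⁻¹ s⁻¹, Ea = 65.0 kJ mol⁻¹)
    substrate → target (k = 2.74 × 10⁻⁴ s⁻¹, Ea = 115 kJ mol⁻¹)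
    2 substrate → self-condensation product (k = 0.148 L mol⁻¹ s⁻¹, Ea = 53.0 kJ mol⁻¹)
    target ⇌ isomer of the product (K = 18.0, k = 0.00535 s⁻¹, Ea = 105 kJ mol⁻¹, ΔH = −61.0 kJ mol⁻¹)
    (constants at 80 °C)

Read teal at 40 min instead: the age shrinks to 0.352 h, and the half-share time gives 93.4%. The simulation gives 92.5%.

All runs were generated by integration for substances that don't exist, and the scatter is random.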